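(The numbers in the tables are simulated with made-up constants; noise was put on by code.)

At 6.0 h a flask is read either with solid monomer still in it or with its charge used up, so the reckoning compares that time with a lifetime of the charge.

| flask | solid monomer | initiator | remark | time |
|---|---|---|---|---|
| maple | 0.11 M | 7.3 mol% | run made earlier |  |
| zeta | 0.10 M | 4 mol% |  | 6.0 h |
| gamma | 0.20 M | 4 mol% |  | 6.0 h |
| beta | 0.20 M | 7.3 mol% |  | 6.0 h |
| alpha | 0.10 M | 7.3 mol% |  | 6.0 h |

maple run (percent of the solid monomer charged)

| time / min | monomer in chains / % | solid monomer / % |
|---|---|---|
| 10.0 | 1 | 92 |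
| 15.0 | 2 | 94 |
| 25.0 | 2 | 84 |
| 40.0 | 7 | 80 |
| 50.0 | 11 | 79 |
| 80.0 | 18 | 70 |
| 120 | 30 | 52 |

(each reading ± 2 percentage points)

- the flasks put in order of amount of monomer in chains, in percent of the solid monomer charged, best first, at 6.0 h (zeta / gamma / beta / alpha)
- the same order at 25 h (zeta / gamma / beta / alpha)
- the amount of monomer in chains, in percent of the solid monomer charged of the flask you put first, at 6.0 h
- the amount of monomer in chains, in percent of the solid monomer charged of the flask you put last, at 6.0 h

- solid monomer is a solid; its amount is given per volume of the solution
- at the start none of the solid monomer is in solution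
- no earlier run changes the charge of initiator; that part of a forecast is a guess

The lag counts for little, 15.0 min against 6.0 h. The rate into chains counts in full, because a flask still holding solid has in chains that rate times the time. Its link to initiator is a guess, taken here as proportional to loading and, in percent of charge, free of the charge. The solid lost without reaching chains is assumed constant per volume, so it weighs twice as much at 0.10 M as at 0.20 M. It is a difference of two slopes and carries the scatter of both.

Between 40.0 min and 120 min, maple gains 0.172 h⁻¹ of its charge in chains and loses 0.210 h⁻¹ as solid. The leak, solid lost per volume and time without reaching chains, is then 0.00413 M h⁻¹. The chain share (a selectivity) is the chain rate over the chain rate plus leak/c(solid monomer), and the lifetime is one over that sum.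

Beta's lifetime is 5.18 h and alpha's 4.68 h, both shorter than 6.0 h, so they are read at their shares, 89.3% and 80.7%. At 4 mol% the chain rate is 0.0945 h⁻¹. The lifetimes of gamma, 8.68 h, and zeta, 7.37 h, exceed 6.0 h, so this reckoning ties them at 56.7%. At 25 h their shares are 82.1% and 69.6%.

The forecast gives beta > alpha > gamma > zeta at 6.0 h and beta > alpha > gamma > zeta at 25 h, with 89% (72% to 98%) and 52% (38% to 72%). On charge it says: “Higher charge should dissolve faster and consume the last monomer faster”. This reckoning differs at 25 h: gamma's share, 82.1%, stands above alpha's, 80.7%, where the forecast puts alpha before gamma.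

The flasks give beta > alpha > zeta > gamma at 6.0 h, with beta at 88.1% and gamma at 58.8%, and beta > gamma > alpha > zeta at 25 h.

    free monomer + living end → monomer in chains + living end, rate k1*[living end]*[free monomer] (k = 4.90 M⁻¹ min⁻¹)
    free monomer → uncatalysed product (k = 0.00870 min⁻¹)
    solid monomer ⇌ free monomer, rate k3*(cs3 - [free monomer]) while solid is left; crystals form when [free monomer] > cs3 (solubility = 10.0 mM, k = 0.470 min⁻¹)
    free monomer + initiator → living end + monomer in chains (k = 2.10 M⁻¹ min⁻¹)

At 25 h, gamma stands at 80.9% against its share of 82.1%, and zeta at 67.6% against 69.6%. For the neighbour of beta charged with 12 mol% of initiator, the chain rate scales to 0.284 h⁻¹ and the leak stays. That gives a lifetime of 3.29 h and a share of 93.2%. That flask holds 92.0% in chains and 7.97% as uncatalysed product at 6.00 h.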